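**Retrosynthetic overview**
- Target ⇐ global hydrogenolysis of its octabenzyl ether; the (2S) centre is secured by a Rh-catalysed transfer-hydrogenation kinetic resolution of the racemic protected flavanone.
- Flavanone ring C (closed last) ⇐ Mitsunobu O1–C2 closure of a β-hydroxy ketone ⇐ key C–C bond (C2–C3 of the flavanone): intermolecular aldol addition of the dianion of 2′-hydroxy-4′,6′-bis(benzyloxy)acetophenone to a flavone-bearing biaryl aldehyde.
- Biaryl aldehyde ⇐ Suzuki–Miyaura coupling (2′–8″ bond) of tetra-O-benzyl-luteolin-8-boronate with 2-bromo-3,4-bis(benzyloxy)benzaldehyde.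
- Flavone ⇐ Claisen–Schmidt condensation of the 3′-iodinated acetophenone with 3,4-bis(benzyloxy)benzaldehyde, then I2/DMSO oxidative cyclisation.
- Ring order: flavone pyranone ring first, biaryl bond second, flavanone pyranone ring last.

Assumption: the SMILES defines only C2 (S) and gives no descriptor for the 2′–8″ biaryl axis, so the axis is not controlled; the biaryl aldehyde and everything after it are carried as mixtures of axial isomers if the axis is configurationally stable.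

**Route**

Step 1
Reactants: 1 2′,4′,6′-trihydroxyacetophenone
Product: 2 1-[2,4-bis(benzyloxy)-6-hydroxyphenyl]ethan-1-one
Conditions: BnBr (2.1 equiv), K2CO3 (2.2 equiv), DMF, rt
Reagents that add atoms: benzyl bromide, BrCc1ccccc1
Why: Williamson ether synthesis in which the two non-chelated phenols alkylate while the OH hydrogen-bonded to the acetyl group stays free.

Step 2
Reactants: 2 1-[2,4-bis(benzyloxy)-6-hydroxyphenyl]ethan-1-one
Product: 3 1-[4,6-bis(benzyloxy)-2-hydroxy-3-iodophenyl]ethan-1-one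
Conditions: NIS (1.05 equiv), TFA (0.1 equiv), MeCN, 0 °C → rt
Reagents that add atoms: N-iodosuccinimide, O=C1CCC(=O)N1I
Why: Electrophilic aromatic iodination directed ortho to the free chelated phenol, at the carbon that becomes C8 of the flavone (regiochemistry confirmed by NOE of the remaining ring H to both OCH2Ph groups).

Step 3
Reactants: 3 1-[4,6-bis(benzyloxy)-2-hydroxy-3-iodophenyl]ethan-1-one; 4 3,4-bis(benzyloxy)benzaldehyde
Product: 5 (E)-1-[4,6-bis(benzyloxy)-2-hydroxy-3-iodophenyl]-3-[3,4-bis(benzyloxy)phenyl]prop-2-en-1-one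
Conditions: KOH (50% aq.), EtOH/THF, rt, 48 h; then dilute HCl
Reagents that add atoms: none
Why: Claisen–Schmidt (crossed aldol) condensation of a methyl ketone with a non-enolisable aldehyde, giving the conjugated (E)-chalcone after E1cB dehydration.

Step 4
Reactants: 5 (E)-1-[4,6-bis(benzyloxy)-2-hydroxy-3-iodophenyl]-3-[3,4-bis(benzyloxy)phenyl]prop-2-en-1-one
Product: 6 5,7-bis(benzyloxy)-2-[3,4-bis(benzyloxy)phenyl]-8-iodo-4H-chromen-4-one
Conditions: I2 (0.1 equiv), DMSO, 130 °C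
Reagents that add atoms: none
Why: Iodine-catalysed oxidative cyclisation (intramolecular oxa-Michael addition then dehydrogenation, DMSO as terminal oxidant); only the 2′-OH is free, so the iodine ends up unambiguously at C8.

Step 5
Reactants: 6 5,7-bis(benzyloxy)-2-[3,4-bis(benzyloxy)phenyl]-8-iodo-4H-chromen-4-one
Product: 7 5,7-bis(benzyloxy)-2-[3,4-bis(benzyloxy)phenyl]-8-(4,4,5,5-tetramethyl-1,3,2-dioxaborolan-2-yl)-4H-chromen-4-one
Conditions: B2pin2 (1.5 equiv), PdCl2(dppf) (5 mol%), KOAc (3 equiv), 1,4-dioxane, 90 °C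
Reagents that add atoms: bis(pinacolato)diboron, CC1(C)OB(OC1(C)C)B1OC(C)(C)C(C)(C)O1
Why: Miyaura borylation of the aryl iodide with the weak base KOAc, which leaves the flavone and benzyl ethers untouched and avoids premature Suzuki homocoupling.

Step 6
Reactants: 8 2-bromo-3-hydroxy-4-methoxybenzaldehyde
Product: 9 2-bromo-3,4-dihydroxybenzaldehyde
Conditions: BBr3 (3 equiv), CH2Cl2, −78 °C → rt; then H2O
Reagents that add atoms: none
Why: Lewis-acid-mediated aryl methyl ether cleavage (O–B coordination then bromide SN2 at methyl), which the aryl bromide and aldehyde tolerate at low temperature.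

Step 7
Reactants: 9 2-bromo-3,4-dihydroxybenzaldehyde
Product: 10 2-bromo-3,4-bis(benzyloxy)benzaldehyde
Conditions: BnBr (2.3 equiv), K2CO3 (2.5 equiv), DMF, 50 °C
Reagents that add atoms: benzyl bromide, BrCc1ccccc1
Why: Williamson ether synthesis on both catechol oxygens, so that every hydroxyl of the target carries the same hydrogenolysable group.

Step 8
Reactants: 7 5,7-bis(benzyloxy)-2-[3,4-bis(benzyloxy)phenyl]-8-(4,4,5,5-tetramethyl-1,3,2-dioxaborolan-2-yl)-4H-chromen-4-one; 10 2-bromo-3,4-bis(benzyloxy)benzaldehyde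
Product: 11 3,4-bis(benzyloxy)-2-{5,7-bis(benzyloxy)-2-[3,4-bis(benzyloxy)phenyl]-4-oxo-4H-chromen-8-yl}benzaldehyde
Conditions: Pd(OAc)2 (5 mol%), SPhos (10 mol%), K3PO4 (3 equiv), toluene/H2O (10:1), 90 °C
Reagents that add atoms: none
Why: Suzuki–Miyaura cross-coupling in which the bulky electron-rich biarylphosphine permits the tetra-ortho-substituted biaryl and the ortho-formyl group accelerates oxidative addition of the bromide.

Step 9
Reactants: 2 1-[2,4-bis(benzyloxy)-6-hydroxyphenyl]ethan-1-one; 11 3,4-bis(benzyloxy)-2-{5,7-bis(benzyloxy)-2-[3,4-bis(benzyloxy)phenyl]-4-oxo-4H-chromen-8-yl}benzaldehyde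
Product: 13 1-[2,4-bis(benzyloxy)-6-hydroxyphenyl]-3-{3,4-bis(benzyloxy)-2-[5,7-bis(benzyloxy)-2-(3,4-bis(benzyloxy)phenyl)-4-oxo-4H-chromen-8-yl]phenyl}-3-hydroxypropan-1-one (racemic at the carbinol carbon), via dilithium enolate-phenoxide dianion 12 (not isolated)
Conditions: 2 (1.5 equiv), LiN(iPr)2 (3.1 equiv), THF, −78 → −20 °C; then 11, −78 °C, 1 h; AcOH quench at −78 °C
Reagents that add atoms: none
Why: Directed intermolecular aldol addition of a preformed lithium enolate, which at −78 °C attacks only the aldehyde and not the vinylogous-ester flavone carbonyl; the carbinol centre is formed racemic on purpose because C2 is settled in step 11.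

Step 10
Reactants: 13 the β-hydroxy ketone from step 9
Product: 14 5,7-bis(benzyloxy)-2-{3,4-bis(benzyloxy)-2-[5,7-bis(benzyloxy)-2-(3,4-bis(benzyloxy)phenyl)-4-oxo-4H-chromen-8-yl]phenyl}-2,3-dihydro-4H-chromen-4-one (racemic at C2)
Conditions: PPh3 (1.5 equiv), DIAD (1.5 equiv), THF, 0 °C → rt
Reagents that add atoms: none
Why: Intramolecular Mitsunobu etherification in which the acidic chelated phenol displaces the activated benzylic alcohol to close the six-membered ring C under neutral conditions.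

Step 11
Reactants: 14 the racemic protected flavanone
Product: 15 (2S)-5,7-bis(benzyloxy)-2-{3,4-bis(benzyloxy)-2-[5,7-bis(benzyloxy)-2-(3,4-bis(benzyloxy)phenyl)-4-oxo-4H-chromen-8-yl]phenyl}-2,3-dihydro-4H-chromen-4-one
Conditions: Cp*RhCl[(R,R)-TsDPEN] (1 mol%), HCO2H/Et3N (5:2), EtOAc, rt, to ca. 55% conversion (chiral HPLC shows no 2R isomer left); chromatography
Reagents that add atoms: none
Why: Noyori–Ikariya asymmetric transfer hydrogenation run as a kinetic resolution: the (R,R)-catalyst forms 4R carbinols and so reduces only the (2R)-flavanone (hydride anti to the 2-aryl group, giving the cis-(2R,4R)-flavan-4-ol), leaving the (2S)-flavanone, which is separated from the more polar alcohol.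

Step 12
Reactants: 15 the (2S)-octabenzyl ether
Product: 16 (2S)-2-{2-[2-(3,4-dihydroxyphenyl)-5,7-dihydroxy-4-oxo-4H-chromen-8-yl]-3,4-dihydroxyphenyl}-5,7-dihydroxy-2,3-dihydro-4H-chromen-4-one (target)
Conditions: H2 (1 atm), Pd/C (10 wt% Pd on carbon), THF/MeOH (1:1), rt, monitored by LC-MS; reversed-phase HPLC (0.1% HCO2H)
Reagents that add atoms: none
Why: Catalytic hydrogenolysis of the eight benzyl ethers under neutral conditions, which neither opens nor epimerises the base-sensitive flavanone and, stopped at full debenzylation, leaves the flavone C2=C3 bond and both ketones intact.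

**Compound list**
1 | 2′,4′,6′-trihydroxyacetophenone | CC(=O)c1c(O)cc(O)cc1O | starting material
2 | 1-[2,4-bis(benzyloxy)-6-hydroxyphenyl]ethan-1-one | CC(=O)c1c(O)cc(OCc2ccccc2)cc1OCc1ccccc1 | intermediate
3 | 1-[4,6-bis(benzyloxy)-2-hydroxy-3-iodophenyl]ethan-1-one | CC(=O)c1c(O)c(I)c(OCc2ccccc2)cc1OCc1ccccc1 | intermediate
4 | 3,4-bis(benzyloxy)benzaldehyde | O=Cc1ccc(OCc2ccccc2)c(OCc2ccccc2)c1 | starting material
5 | (E)-1-[4,6-bis(benzyloxy)-2-hydroxy-3-iodophenyl]-3-[3,4-bis(benzyloxy)phenyl]prop-2-en-1-one | O=C(/C=C/c1ccc(OCc2ccccc2)c(OCc2ccccc2)c1)c1c(O)c(I)c(OCc2ccccc2)cc1OCc1ccccc1 | intermediate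
6 | 5,7-bis(benzyloxy)-2-[3,4-bis(benzyloxy)phenyl]-8-iodo-4H-chromen-4-one | O=c1cc(-c2ccc(OCc3ccccc3)c(OCc3ccccc3)c2)oc2c(I)c(OCc3ccccc3)cc(OCc3ccccc3)c12 | intermediate
7 | 5,7-bis(benzyloxy)-2-[3,4-bis(benzyloxy)phenyl]-8-(4,4,5,5-tetramethyl-1,3,2-dioxaborolan-2-yl)-4H-chromen-4-one | O=c1cc(-c2ccc(OCc3ccccc3)c(OCc3ccccc3)c2)oc2c(B3OC(C)(C)C(C)(C)O3)c(OCc3ccccc3)cc(OCc3ccccc3)c12 | intermediate
8 | 2-bromo-3-hydroxy-4-methoxybenzaldehyde | COc1ccc(C=O)c(Br)c1O | starting material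
9 | 2-bromo-3,4-dihydroxybenzaldehyde | O=Cc1ccc(O)c(O)c1Br | intermediate
10 | 2-bromo-3,4-bis(benzyloxy)benzaldehyde | O=Cc1ccc(OCc2ccccc2)c(OCc2ccccc2)c1Br | intermediate
11 | 3,4-bis(benzyloxy)-2-{5,7-bis(benzyloxy)-2-[3,4-bis(benzyloxy)phenyl]-4-oxo-4H-chromen-8-yl}benzaldehyde | O=Cc1ccc(OCc2ccccc2)c(OCc2ccccc2)c1-c1c(OCc2ccccc2)cc(OCc2ccccc2)c2c(=O)cc(-c3ccc(OCc4ccccc4)c(OCc4ccccc4)c3)oc12 | intermediate
12 | dilithium 1-[2,4-bis(benzyloxy)-6-oxidophenyl]ethen-1-olate (dianion of 2) | [Li+].[Li+].C=C([O-])c1c([O-])cc(OCc2ccccc2)cc1OCc1ccccc1 | intermediate (not isolated)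
13 | 1-[2,4-bis(benzyloxy)-6-hydroxyphenyl]-3-{3,4-bis(benzyloxy)-2-[5,7-bis(benzyloxy)-2-(3,4-bis(benzyloxy)phenyl)-4-oxo-4H-chromen-8-yl]phenyl}-3-hydroxypropan-1-one, racemic at the carbinol carbon | O=C(CC(O)c1ccc(OCc2ccccc2)c(OCc2ccccc2)c1-c1c(OCc2ccccc2)cc(OCc2ccccc2)c2c(=O)cc(-c3ccc(OCc4ccccc4)c(OCc4ccccc4)c3)oc12)c1c(O)cc(OCc2ccccc2)cc1OCc1ccccc1 | intermediate
14 | 5,7-bis(benzyloxy)-2-{3,4-bis(benzyloxy)-2-[5,7-bis(benzyloxy)-2-(3,4-bis(benzyloxy)phenyl)-4-oxo-4H-chromen-8-yl]phenyl}-2,3-dihydro-4H-chromen-4-one, racemic at C2 | O=C1CC(c2ccc(OCc3ccccc3)c(OCc3ccccc3)c2-c2c(OCc3ccccc3)cc(OCc3ccccc3)c3c(=O)cc(-c4ccc(OCc5ccccc5)c(OCc5ccccc5)c4)oc23)Oc2cc(OCc3ccccc3)cc(OCc3ccccc3)c21 | intermediate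
15 | (2S)-5,7-bis(benzyloxy)-2-{3,4-bis(benzyloxy)-2-[5,7-bis(benzyloxy)-2-(3,4-bis(benzyloxy)phenyl)-4-oxo-4H-chromen-8-yl]phenyl}-2,3-dihydro-4H-chromen-4-one | O=C1C[C@@H](c2ccc(OCc3ccccc3)c(OCc3ccccc3)c2-c2c(OCc3ccccc3)cc(OCc3ccccc3)c3c(=O)cc(-c4ccc(OCc5ccccc5)c(OCc5ccccc5)c4)oc23)Oc2cc(OCc3ccccc3)cc(OCc3ccccc3)c21 | intermediate
16 | (2S)-2-{2-[2-(3,4-dihydroxyphenyl)-5,7-dihydroxy-4-oxo-4H-chromen-8-yl]-3,4-dihydroxyphenyl}-5,7-dihydroxy-2,3-dihydro-4H-chromen-4-one | O=C1C[C@@H](c2ccc(O)c(O)c2-c2c(O)cc(O)c3c(=O)cc(-c4ccc(O)c(O)c4)oc23)Oc2cc(O)cc(O)c21 | target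

**Totals**
Total step count: 12.
Longest linear sequence: 10 steps (1 → 2 → 3 → 5 → 6 → 7 → 11 → 13 → 14 → 15 → 16); the branch from 8 joins at step 8.

**Three steps most likely to fail**

Step 8 (tetra-ortho-substituted Suzuki coupling). The boronate 7 may protodeboronate, and its preparation from the hindered iodide 6 in step 5 is itself delicate. The fallback reverses the roles of the partners. It sets out from 10, which is borylated (B2pin2, PdCl2(dppf), KOAc, 1,4-dioxane, 90 °C) to 3,4-bis(benzyloxy)-2-(4,4,5,5-tetramethyl-1,3,2-dioxaborolan-2-yl)benzaldehyde F1. F1 is then coupled with the iodoflavone 6 (Pd(OAc)2, SPhos, K3PO4, toluene/H2O, 90 °C) and the route is rejoined at 11, with step 5 bypassed.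

Step 10 (Mitsunobu closure at a hindered, electron-rich benzylic carbinol). Elimination may compete with substitution. The fallback sets out from 13, which is dehydrated (TsOH·H2O cat., toluene, 60 °C) to (E)-1-[2,4-bis(benzyloxy)-6-hydroxyphenyl]-3-{3,4-bis(benzyloxy)-2-[5,7-bis(benzyloxy)-2-(3,4-bis(benzyloxy)phenyl)-4-oxo-4H-chromen-8-yl]phenyl}prop-2-en-1-one F2. F2 is cyclised by base-mediated intramolecular oxa-Michael addition (NaOAc, EtOH/THF, reflux, unreacted chalcone recycled) and the route is rejoined at 14.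

Step 11 (kinetic resolution). The bulky ortho-biaryl ring B and the axial isomers may lower the selectivity factor, or the catalyst may begin to touch the flavone. The fallback replaces the catalytic resolution by a physical one. It sets out from 14, which is separated by preparative supercritical-fluid chromatography on an amylose tris(3,5-dimethylphenylcarbamate) chiral stationary phase (CO2/iPrOH), and the (2S) fractions rejoin the route at 15. No new compound is made (F0).

Further compounds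
F1 | step 8 | 3,4-bis(benzyloxy)-2-(4,4,5,5-tetramethyl-1,3,2-dioxaborolan-2-yl)benzaldehyde | O=Cc1ccc(OCc2ccccc2)c(OCc2ccccc2)c1B1OC(C)(C)C(C)(C)O1
F2 | step 10 | (E)-1-[2,4-bis(benzyloxy)-6-hydroxyphenyl]-3-{3,4-bis(benzyloxy)-2-[5,7-bis(benzyloxy)-2-(3,4-bis(benzyloxy)phenyl)-4-oxo-4H-chromen-8-yl]phenyl}prop-2-en-1-one | O=C(/C=C/c1ccc(OCc2ccccc2)c(OCc2ccccc2)c1-c1c(OCc2ccccc2)cc(OCc2ccccc2)c2c(=O)cc(-c3ccc(OCc4ccccc4)c(OCc4ccccc4)c3)oc12)c1c(O)cc(OCc2ccccc2)cc1OCc1ccccc1
F0 | step 11 | none | none
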